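**Plan**

1. Locants: chain C1–C8 (C1 ester carbon, C2, C3 and C6 the stereocenters, C3 and C6 the dioxane carbons, C7–C8 the link) and cyclohexenone C1'–C6' (C1' carbonyl, C2' methyl-bearing, C3' chain-bearing, C4' gem-dimethyl, C5', C6').
2. Retrosynthesis cuts C5'–C6' and C3'–C4'. The C2'=C3' enone with a CH2 (C8) on C3' is the tautomer of a C1'-siloxy cyclohexene with an exocyclic C3'=C8 bond, the Diels–Alder adduct of a 2-siloxy vinylallene (C6'=C1'–C2'=C3'=C8) and methacrolein; its CHO stands in for the second C4' methyl.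
3. Further cuts: vinylallene from a C6 propanoic-acid arm (ketene + acyl ylide), the arm from an allyl group, C6–C7 by allylsilane addition to a cyclic peroxycarbenium ion, and O–C3 by intramolecular SN2 of a hydroperoxy ketal on a C3 mesylate.
4. Forward order: aldol chain, then the 1,2-dioxane ring (step 6), quaternary C6 (step 7), the three-carbon arm, and the cyclohexenone ring last (steps 12–15).
5. Stereochemistry: C2 and C3 from an oxazolidinone-controlled syn-aldol, C3 then inverted in the ring closure, C6 by axial attack on the half-chair peroxycarbenium ion cis to the equatorial C3 side chain; the cyclohexenone has no stereocenter.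

Key step: step 14

Remark: compounds 1, 2, 11, 18 and 23 are taken as purchased; the ketal carbon of 9 and 10, the allene axis of 21 and 22, and C4' of 24–26 form as mixtures that are later destroyed, so they are left undefined in the SMILES.

Step 1
Reactants: 1 4-methylpent-4-enal; 2 (4R)-4-benzyl-3-propanoyl-1,3-oxazolidin-2-one
Product: 5 (4R)-4-benzyl-3-[(2R,3S)-3-hydroxy-2,6-dimethylhept-6-enoyl]-1,3-oxazolidin-2-one, via boron enolate 3 (not isolated), via boron aldolate 4 (not isolated)
Conditions: n-Bu2BOTf, i-Pr2NEt, CH2Cl2, −78 to 0 °C; then 1, −78 to 0 °C; pH 7 buffer, MeOH, H2O2, 0 °C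
Reagents that add atoms: none
Why: Evans syn-aldol, in which the Z dibutylboron enolate reacts through a Zimmerman–Traxler chair with one face shielded by the (R)-benzyl auxiliary, so C2 (R) and C3 (S) should be set together.

Step 2
Reactants: 5 (4R)-4-benzyl-3-[(2R,3S)-3-hydroxy-2,6-dimethylhept-6-enoyl]-1,3-oxazolidin-2-one
Product: 6 (2S,3S)-2,6-dimethylhept-6-ene-1,3-diol
Conditions: LiBH4, MeOH (1 equiv), THF, 0 °C
Reagents that add atoms: none
Why: Reductive cleavage of the N-acyl oxazolidinone leaves C2 and C3 untouched and takes C1 off the carbonyl level, so the later C3 sulfonate cannot undergo β-elimination.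

Step 3
Reactants: 6 (2S,3S)-2,6-dimethylhept-6-ene-1,3-diol
Product: 7 (2S,3S)-1-[(tert-butyldimethylsilyl)oxy]-2,6-dimethylhept-6-en-3-ol
Conditions: TBSCl, imidazole, CH2Cl2, 0 °C
Reagents that add atoms: tert-butyldimethylsilyl chloride CC(C)(C)[Si](C)(C)Cl
Why: Silylation should select the primary over the secondary hydroxyl on steric grounds.

Step 4
Reactants: 7 (2S,3S)-1-[(tert-butyldimethylsilyl)oxy]-2,6-dimethylhept-6-en-3-ol
Product: 8 (2S,3S)-1-[(tert-butyldimethylsilyl)oxy]-2,6-dimethylhept-6-en-3-yl methanesulfonate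
Conditions: MsCl, Et3N, CH2Cl2, 0 °C
Reagents that add atoms: methanesulfonyl chloride CS(=O)(=O)Cl
Why: O-Sulfonylation with retention makes C3 the electrophile for the ring closure.

Step 5
Reactants: 8 (2S,3S)-1-[(tert-butyldimethylsilyl)oxy]-2,6-dimethylhept-6-en-3-yl methanesulfonate
Product: 9 (2S,3S)-1-[(tert-butyldimethylsilyl)oxy]-6-hydroperoxy-6-methoxy-2-methylheptan-3-yl methanesulfonate (both C6 epimers)
Conditions: O3, CH2Cl2/MeOH (4:1), −78 °C; N2 purge, concentrate below 20 °C
Reagents that add atoms: ozone [O-][O+]=O; methanol CO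
Why: Ozonolysis in methanol cleaves the 1,1-disubstituted alkene to formaldehyde and the more substituted carbonyl oxide, which methanol traps as the α-methoxy hydroperoxide (Criegee trapping), placing both peroxide oxygens on C6.

Step 6
Reactants: 9 (2S,3S)-1-[(tert-butyldimethylsilyl)oxy]-6-hydroperoxy-6-methoxy-2-methylheptan-3-yl methanesulfonate
Product: 10 tert-butyl{(2S)-2-[(3R)-6-methoxy-6-methyl-1,2-dioxan-3-yl]propoxy}dimethylsilane (both ketal epimers)
Conditions: KOtBu, 18-crown-6, THF, 0 °C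
Reagents that add atoms: none
Why: Intramolecular alkylation of the hydroperoxy ketal anion (6-exo-tet SN2) should close the 1,2-dioxane with inversion at C3, turning the (3S)-mesylate into the (3R)-peroxide of the target.

Step 7
Reactants: 10 tert-butyl{(2S)-2-[(3R)-6-methoxy-6-methyl-1,2-dioxan-3-yl]propoxy}dimethylsilane; 11 allyltrimethylsilane
Product: 12 tert-butyl{(2S)-2-[(3R,6S)-6-methyl-6-(prop-2-en-1-yl)-1,2-dioxan-3-yl]propoxy}dimethylsilane
Conditions: TiCl4, CH2Cl2, −78 °C
Reagents that add atoms: none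
Why: Hosomi–Sakurai allylation of the cyclic peroxycarbenium ion released by TiCl4 from either ketal epimer, where axial attack on the half-chair with the C3 side chain pseudo-equatorial should place the allyl group cis to that side chain and the methyl equatorial, which is the C6 configuration of the target.

Step 8
Reactants: 12 tert-butyl{(2S)-2-[(3R,6S)-6-methyl-6-(prop-2-en-1-yl)-1,2-dioxan-3-yl]propoxy}dimethylsilane
Product: 13 (2R)-2-[(3R,6S)-6-methyl-6-(prop-2-en-1-yl)-1,2-dioxan-3-yl]propanoic acid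
Conditions: CrO3, H2SO4, H2O, acetone, 0 °C
Reagents that add atoms: water O
Why: Jones oxidation cleaves the primary silyl ether in the acidic medium and oxidizes the alcohol through the aldehyde hydrate to the acid, while the dialkyl peroxide and the terminal alkene should be inert.

Step 9
Reactants: 13 (2R)-2-[(3R,6S)-6-methyl-6-(prop-2-en-1-yl)-1,2-dioxan-3-yl]propanoic acid
Product: 14 methyl (2R)-2-[(3R,6S)-6-methyl-6-(prop-2-en-1-yl)-1,2-dioxan-3-yl]propanoate
Conditions: TMSCHN2, toluene/MeOH, 0 °C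
Reagents that add atoms: (trimethylsilyl)diazomethane C[Si](C)(C)C=[N+]=[N-]
Why: Esterification with the diazoalkane is non-basic, which avoids epimerization at C2 and retro-oxa-Michael opening of the β-peroxy ester.

Step 10
Reactants: 14 methyl (2R)-2-[(3R,6S)-6-methyl-6-(prop-2-en-1-yl)-1,2-dioxan-3-yl]propanoate
Product: 16 methyl (2R)-2-[(3R,6R)-6-(3-hydroxypropyl)-6-methyl-1,2-dioxan-3-yl]propanoate, via alkylborane 15 (not isolated)
Conditions: 9-BBN, THF, 0 °C to rt; then NaOAc, H2O2, H2O, 0 °C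
Reagents that add atoms: hydrogen peroxide OO
Why: Anti-Markovnikov hydroboration of the monosubstituted alkene with the bulky borane and buffered oxidation should give the primary alcohol without touching the hindered dialkyl peroxide or the ester.

Step 11
Reactants: 16 methyl (2R)-2-[(3R,6R)-6-(3-hydroxypropyl)-6-methyl-1,2-dioxan-3-yl]propanoate
Product: 17 3-[(3S,6R)-6-[(2R)-1-methoxy-1-oxopropan-2-yl]-3-methyl-1,2-dioxan-3-yl]propanoic acid
Conditions: TEMPO (cat.), PhI(OAc)2, MeCN/pH 7 buffer, rt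
Reagents that add atoms: water O
Why: Oxoammonium (TEMPO) oxidation takes the primary alcohol through the aldehyde hydrate to the acid under near-neutral conditions.

Step 12
Reactants: 17 3-[(3S,6R)-6-[(2R)-1-methoxy-1-oxopropan-2-yl]-3-methyl-1,2-dioxan-3-yl]propanoic acid; 18 3-(triphenyl-λ5-phosphanylidene)butan-2-one
Product: 21 methyl (2R)-2-[(3R,6S)-6-methyl-6-(4-methyl-5-oxohexa-2,3-dien-1-yl)-1,2-dioxan-3-yl]propanoate, via acid chloride 19 (not isolated), via ketene 20 (not isolated)
Conditions: (COCl)2, DMF (cat.), CH2Cl2, 0 °C to rt, evaporate; then 18, Et3N, CH2Cl2, 0 °C to rt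
Reagents that add atoms: none
Why: Dehydrohalogenation of the acid chloride gives the ketene, whose Wittig reaction with the acyl-stabilized ylide should form the trisubstituted allenyl ketone (ketene–Wittig allene synthesis) with C3' as the central allene carbon.

Step 13
Reactants: 21 methyl (2R)-2-[(3R,6S)-6-methyl-6-(4-methyl-5-oxohexa-2,3-dien-1-yl)-1,2-dioxan-3-yl]propanoate
Product: 22 methyl (2R)-2-[(3R,6S)-6-{5-[(tert-butyldimethylsilyl)oxy]-4-methylhexa-2,3,5-trien-1-yl}-6-methyl-1,2-dioxan-3-yl]propanoate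
Conditions: TBSOTf, Et3N, CH2Cl2, −78 °C
Reagents that add atoms: tert-butyldimethylsilyl trifluoromethanesulfonate CC(C)(C)[Si](C)(C)OS(=O)(=O)C(F)(F)F
Why: Soft enolization of the methyl ketone at its only α-hydrogens and O-silylation should give the 2-siloxy vinylallene, the low temperature suppressing amine-induced isomerization of the allenone.

Step 14
Reactants: 22 methyl (2R)-2-[(3R,6S)-6-{5-[(tert-butyldimethylsilyl)oxy]-4-methylhexa-2,3,5-trien-1-yl}-6-methyl-1,2-dioxan-3-yl]propanoate; 23 2-methylprop-2-enal (methacrolein)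
Product: 25 methyl (2R)-2-[(3R,6R)-6-[2-(6-formyl-2,6-dimethyl-3-oxocyclohex-1-en-1-yl)ethyl]-6-methyl-1,2-dioxan-3-yl]propanoate (both C4' epimers), via silyl dienol ether cycloadduct 24 (not isolated)
Conditions: 23 (5 equiv), BHT, toluene, 80 °C; then 1 M HCl, THF, 0 °C to rt
Reagents that add atoms: none
Why: Thermal normal-demand Diels–Alder reaction in which the HOMO of the 2-siloxy vinylallene (diene C6'=C1'(OTBS)–C2'(CH3)=C3', using the proximal π bond of the allene) combines with the LUMO of methacrolein in a concerted, asynchronous suprafacial/suprafacial process; the closest known reaction types are Diels–Alder reactions of 2-siloxy dienes with α-substituted enals and of vinylallenes, whose sp terminus tolerates bond formation to a fully substituted carbon. The cyclohexene ring closes in one [4+2] event that forms C5'–C6' and C3'–C4' together, and the acid work-up cleaves the silyl dienol ether with protonation at the exocyclic carbon C8, which moves the double bond into the ring as the tetrasubstituted C2'=C3' enone. The selectivity needed is regioselectivity: the siloxy group on C1' makes the CH2 terminus C6' the most nucleophilic site, so it bonds to the β-CH2 of the enal and the allene carbon C3' joins the α-carbon bearing CH3 and CHO (para orientation). The only new stereocenter, C4'(CH3)(CHO), is not controlled and need not be, because step 15 turns CHO into the second methyl; the exocyclic alkene geometry and the allene axis vanish likewise. Periselectivity (diene versus [2+2] at the allene, C=C versus C=O of the enal) should be secured by the s-cis bias of the 2,3-disubstituted diene and by the absence of a Lewis acid.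

Step 15
Reactants: 25 methyl (2R)-2-[(3R,6R)-6-[2-(6-formyl-2,6-dimethyl-3-oxocyclohex-1-en-1-yl)ethyl]-6-methyl-1,2-dioxan-3-yl]propanoate
Product: 27 methyl (2R)-2-[(3R,6R)-6-methyl-6-[2-(2,6,6-trimethyl-3-oxocyclohex-1-en-1-yl)ethyl]-1,2-dioxan-3-yl]propanoate (diacarperoxide A), via tosylhydrazone 26 (not isolated)
Conditions: TsNHNH2, EtOH, rt; then catecholborane, CHCl3, 0 °C; NaOAc·3H2O, 60 °C
Reagents that add atoms: none
Why: The aldehyde should condense selectively (the hindered conjugated ketone does not), and Kabalka-type reduction of the tosylhydrazone with loss of sulfinate and dinitrogen turns CHO into CH3, removing the activating group of the dienophile.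

**Compound list**

1 | 4-methylpent-4-enal | C=C(C)CCC=O | starting material
2 | (4R)-4-benzyl-3-propanoyl-1,3-oxazolidin-2-one | CCC(=O)N1[C@H](Cc2ccccc2)COC1=O | starting material
3 | dibutylboron Z-enolate of 2 | C/C=C(\OB(CCCC)CCCC)N1[C@H](Cc2ccccc2)COC1=O | intermediate
4 | dibutylboron aldolate of 5 | O=C1OC[C@@H](Cc2ccccc2)N1C(=O)[C@H](C)[C@@H](OB(CCCC)CCCC)CCC(C)=C | intermediate
5 | (4R)-4-benzyl-3-[(2R,3S)-3-hydroxy-2,6-dimethylhept-6-enoyl]-1,3-oxazolidin-2-one | O=C1OC[C@@H](Cc2ccccc2)N1C(=O)[C@H](C)[C@@H](O)CCC(C)=C | intermediate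
6 | (2S,3S)-2,6-dimethylhept-6-ene-1,3-diol | OC[C@H](C)[C@@H](O)CCC(C)=C | intermediate
7 | (2S,3S)-1-[(tert-butyldimethylsilyl)oxy]-2,6-dimethylhept-6-en-3-ol | CC(C)(C)[Si](C)(C)OC[C@H](C)[C@@H](O)CCC(C)=C | intermediate
8 | (2S,3S)-1-[(tert-butyldimethylsilyl)oxy]-2,6-dimethylhept-6-en-3-yl methanesulfonate | CC(C)(C)[Si](C)(C)OC[C@H](C)[C@@H](OS(C)(=O)=O)CCC(C)=C | intermediate
9 | (2S,3S)-1-[(tert-butyldimethylsilyl)oxy]-6-hydroperoxy-6-methoxy-2-methylheptan-3-yl methanesulfonate (C6 epimers) | CC(C)(C)[Si](C)(C)OC[C@H](C)[C@@H](OS(C)(=O)=O)CCC(C)(OC)OO | intermediate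
10 | tert-butyl{(2S)-2-[(3R)-6-methoxy-6-methyl-1,2-dioxan-3-yl]propoxy}dimethylsilane (ketal epimers) | CC(C)(C)[Si](C)(C)OC[C@H](C)[C@H]1CCC(C)(OC)OO1 | intermediate
11 | allyltrimethylsilane | C=CC[Si](C)(C)C | starting material
12 | tert-butyl{(2S)-2-[(3R,6S)-6-methyl-6-(prop-2-en-1-yl)-1,2-dioxan-3-yl]propoxy}dimethylsilane | CC(C)(C)[Si](C)(C)OC[C@H](C)[C@H]1CC[C@@](C)(CC=C)OO1 | intermediate
13 | (2R)-2-[(3R,6S)-6-methyl-6-(prop-2-en-1-yl)-1,2-dioxan-3-yl]propanoic acid | OC(=O)[C@H](C)[C@H]1CC[C@@](C)(CC=C)OO1 | intermediate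
14 | methyl (2R)-2-[(3R,6S)-6-methyl-6-(prop-2-en-1-yl)-1,2-dioxan-3-yl]propanoate | COC(=O)[C@H](C)[C@H]1CC[C@@](C)(CC=C)OO1 | intermediate
15 | B-alkyl-9-borabicyclo[3.3.1]nonane adduct of 14 | COC(=O)[C@H](C)[C@H]1CC[C@@](C)(CCCB2C3CCCC2CCC3)OO1 | intermediate
16 | methyl (2R)-2-[(3R,6R)-6-(3-hydroxypropyl)-6-methyl-1,2-dioxan-3-yl]propanoate | COC(=O)[C@H](C)[C@H]1CC[C@@](C)(CCCO)OO1 | intermediate
17 | 3-[(3S,6R)-6-[(2R)-1-methoxy-1-oxopropan-2-yl]-3-methyl-1,2-dioxan-3-yl]propanoic acid | COC(=O)[C@H](C)[C@H]1CC[C@@](C)(CCC(O)=O)OO1 | intermediate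
18 | 3-(triphenyl-λ5-phosphanylidene)butan-2-one | CC(=O)C(C)=P(c1ccccc1)(c1ccccc1)c1ccccc1 | starting material
19 | methyl (2R)-2-[(3R,6S)-6-(3-chloro-3-oxopropyl)-6-methyl-1,2-dioxan-3-yl]propanoate | COC(=O)[C@H](C)[C@H]1CC[C@@](C)(CCC(Cl)=O)OO1 | intermediate
20 | methyl (2R)-2-[(3R,6S)-6-methyl-6-(3-oxoprop-2-en-1-yl)-1,2-dioxan-3-yl]propanoate (ketene) | COC(=O)[C@H](C)[C@H]1CC[C@@](C)(CC=C=O)OO1 | intermediate
21 | methyl (2R)-2-[(3R,6S)-6-methyl-6-(4-methyl-5-oxohexa-2,3-dien-1-yl)-1,2-dioxan-3-yl]propanoate | COC(=O)[C@H](C)[C@H]1CC[C@@](C)(CC=C=C(C)C(C)=O)OO1 | intermediate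
22 | methyl (2R)-2-[(3R,6S)-6-{5-[(tert-butyldimethylsilyl)oxy]-4-methylhexa-2,3,5-trien-1-yl}-6-methyl-1,2-dioxan-3-yl]propanoate | COC(=O)[C@H](C)[C@H]1CC[C@@](C)(CC=C=C(C)C(=C)O[Si](C)(C)C(C)(C)C)OO1 | intermediate
23 | 2-methylprop-2-enal | CC(=C)C=O | starting material
24 | methyl (2R)-2-[(3R,6S)-6-{2-[3-[(tert-butyldimethylsilyl)oxy]-6-formyl-2,6-dimethylcyclohex-2-en-1-ylidene]ethyl}-6-methyl-1,2-dioxan-3-yl]propanoate | COC(=O)[C@H](C)[C@H]1CC[C@@](C)(CC=C2C(C)=C(O[Si](C)(C)C(C)(C)C)CCC2(C)C=O)OO1 | intermediate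
25 | methyl (2R)-2-[(3R,6R)-6-[2-(6-formyl-2,6-dimethyl-3-oxocyclohex-1-en-1-yl)ethyl]-6-methyl-1,2-dioxan-3-yl]propanoate | COC(=O)[C@H](C)[C@H]1CC[C@@](C)(CCC2=C(C)C(=O)CCC2(C)C=O)OO1 | intermediate
26 | 4-methylbenzenesulfonohydrazone of 25 | COC(=O)[C@H](C)[C@H]1CC[C@@](C)(CCC2=C(C)C(=O)CCC2(C)C=NNS(=O)(=O)c2ccc(C)cc2)OO1 | intermediate
27 | methyl (2R)-2-[(3R,6R)-6-methyl-6-[2-(2,6,6-trimethyl-3-oxocyclohex-1-en-1-yl)ethyl]-1,2-dioxan-3-yl]propanoate (diacarperoxide A) | COC(=O)[C@H](C)[C@H]1CC[C@@](C)(CCC2=C(C)C(=O)CCC2(C)C)OO1 | target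

**Step count and risk**

Total step count: 15. Longest linear sequence: 15 steps (1 to 27).

Steps most likely to fail:

Step 14. The poorly activated 1,1-disubstituted dienophile may react too slowly at temperatures that the silyl dienol ether and the O–O bond tolerate, so that dimerization, [2+2] addition or isomerization of the vinylallene takes over. Fallback, setting out from 21 and returning at 27: a stepwise polar annulation makes the same two ring bonds. Allenone 21 is treated with 1-(2-methylprop-1-en-1-yl)pyrrolidine (the enamine of isobutyraldehyde) in MeCN, the enamine carbon adding to the central allene carbon to form C3'–C4'. Buffered hydrolysis (AcOH, NaOAc, H2O) should give the keto aldehyde F1. Pyrrolidinium acetate then condenses the methyl ketone CH3 with the non-enolizable aldehyde, forming C5'–C6' as a double bond in the cross-conjugated dienone F2. Diimide (potassium azodicarboxylate, AcOH, MeOH) should saturate only the disubstituted C5'=C6' bond, leaving the tetrasubstituted enone and the peroxide, to give 27; steps 13 to 15 are bypassed.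

Step 7. Facial selectivity in the addition to the peroxycarbenium ion may be poor or reversed, and the Lewis acid may trigger O–O heterolysis. Fallback, setting out from 8 and returning at 17: the quaternary peroxide is made without any facial-selectivity requirement, at the price of a separation. Cross-metathesis of 8 with tert-butyl but-3-enoate (second-generation Hoveyda–Grubbs catalyst, CH2Cl2, 40 °C) should give the trisubstituted alkene F3. Mukaiyama–Isayama hydroperoxysilylation (Co(acac)2, O2, Et3SiH) adds the peroxide at the tertiary carbon to give the triethylsilyl peroxide F4 as both C6 epimers. TBAF removes both silyl groups and the peroxide anion closes the ring by 6-exo-tet SN2 with inversion at C3; chromatographic separation of the C6 epimers gives the hydroxy dioxane F5. TEMPO/PhI(OAc)2 oxidation gives the acid F6, TMSCHN2 the diester F7, and TFA cleavage of the tert-butyl ester gives 17.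

Step 15. The neopentyl-type hydrazone may reduce incompletely, with competing attack on the enone or the O–O bond. Fallback, setting out from 25 and returning at 27: deoxygenation through an iodide. NaBH4 (MeOH/CH2Cl2, −78 °C) should reduce only the aldehyde to the neopentyl alcohol F8. Tf2O/2,6-lutidine followed by Bu4NI gives the iodide F9. Radical reduction with (Me3Si)3SiH, Et3B and air at rt then gives 27.

**Further compounds**

F1 | step 14 | methyl (2R)-2-[(3R,6R)-6-(4-acetyl-3-(2-methyl-1-oxopropan-2-yl)pent-3-en-1-yl)-6-methyl-1,2-dioxan-3-yl]propanoate (alkene isomers) | COC(=O)[C@H](C)[C@H]1CC[C@@](C)(CCC(=C(C)C(C)=O)C(C)(C)C=O)OO1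
F2 | step 14 | methyl (2R)-2-[(3R,6R)-6-methyl-6-[2-(2,6,6-trimethyl-3-oxocyclohexa-1,4-dien-1-yl)ethyl]-1,2-dioxan-3-yl]propanoate | COC(=O)[C@H](C)[C@H]1CC[C@@](C)(CCC2=C(C)C(=O)C=CC2(C)C)OO1
F3 | step 7 | tert-butyl (7S,8S)-9-[(tert-butyldimethylsilyl)oxy]-7-(methanesulfonyloxy)-4,8-dimethylnon-3-enoate (alkene isomers) | CC(C)(C)[Si](C)(C)OC[C@H](C)[C@@H](OS(C)(=O)=O)CCC(C)=CCC(=O)OC(C)(C)C
F4 | step 7 | tert-butyl (7S,8S)-9-[(tert-butyldimethylsilyl)oxy]-7-(methanesulfonyloxy)-4,8-dimethyl-4-[(triethylsilyl)peroxy]nonanoate (C4 epimers) | CC(C)(C)[Si](C)(C)OC[C@H](C)[C@@H](OS(C)(=O)=O)CCC(C)(CCC(=O)OC(C)(C)C)OO[Si](CC)(CC)CC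
F5 | step 7 | tert-butyl 3-[(3S,6R)-6-[(2S)-1-hydroxypropan-2-yl]-3-methyl-1,2-dioxan-3-yl]propanoate | OC[C@H](C)[C@H]1CC[C@@](C)(CCC(=O)OC(C)(C)C)OO1
F6 | step 7 | (2R)-2-[(3R,6S)-6-(3-tert-butoxy-3-oxopropyl)-6-methyl-1,2-dioxan-3-yl]propanoic acid | OC(=O)[C@H](C)[C@H]1CC[C@@](C)(CCC(=O)OC(C)(C)C)OO1
F7 | step 7 | methyl (2R)-2-[(3R,6S)-6-(3-tert-butoxy-3-oxopropyl)-6-methyl-1,2-dioxan-3-yl]propanoate | COC(=O)[C@H](C)[C@H]1CC[C@@](C)(CCC(=O)OC(C)(C)C)OO1
F8 | step 15 | methyl (2R)-2-[(3R,6R)-6-[2-(6-(hydroxymethyl)-2,6-dimethyl-3-oxocyclohex-1-en-1-yl)ethyl]-6-methyl-1,2-dioxan-3-yl]propanoate | COC(=O)[C@H](C)[C@H]1CC[C@@](C)(CCC2=C(C)C(=O)CCC2(C)CO)OO1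
F9 | step 15 | methyl (2R)-2-[(3R,6R)-6-[2-(6-(iodomethyl)-2,6-dimethyl-3-oxocyclohex-1-en-1-yl)ethyl]-6-methyl-1,2-dioxan-3-yl]propanoate | COC(=O)[C@H](C)[C@H]1CC[C@@](C)(CCC2=C(C)C(=O)CCC2(C)CI)OO1
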